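**Retrosynthetic overview**

1. Ring numbering: C1 = ring CH carrying the propyl group, O2, C3 (lactone C=O), C4 and C6 (CHMe), C11 (ketone), C15 (CHEt), C16=C17–C18=C19 (diene, C19 carries CH2OH), C22/C23/C25 (CHOH), C26, N27, C28 (amide C=O). The 28-membered macrocycle is the only ring.
2. Enabling feature: C15 is an sp3 stereocentre (H, Et, C14) bonded directly to C16, the terminus of the C16=C17–C18=C19 diene inside the ring. This secondary-alkyl–alkenyl junction is cut into a configurationally defined secondary C15–B bond and a C16–I dienyl iodide. One stereospecific Suzuki–Miyaura event then closes the 28-membered ring, completes the diene and delivers C15 (step 29, the last C–C bond and the only ring formation).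
3. Seco compound 46 ← ester O2–C3 (acid 18 + hydroxy amide 43) ← amide N27–C28 (amine 39 + (S)-2-hydroxypentanoic acid 41).
4. Acid 18 ← C11–C12 acylation of an alkylzirconocene: acid chloride 9 (desymmetrised meso-2,4-dimethylglutaric anhydride, C7=C8 Wittig) + boronic ester 15 (C15–B set by sparteine-mediated lithiation–borylation).
5. Amine 39 ← C19–C20 B-alkyl Suzuki coupling of alkene 27 (C25 from (S)-GABOB; C22/C23 by iridium-catalysed anti-alkoxyallylation) with iodo dienoate 32 (C18=C19 geometry from syn-hydrostannation of an ynoate).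

Key step: step 29

Abbreviations: TBS = tert-butyldimethylsilyl; Bpin = 4,4,5,5-tetramethyl-1,3,2-dioxaborolan-2-yl; Cb = N,N-diisopropylcarbamoyl.

Assumption: the catalyst hands written for the two catalyst-controlled steps (1 and 14) are taken to deliver the isomers drawn; the pseudo-enantiomeric alkaloid ether (DHQ)2AQN or (S)-SEGPHOS would serve if the opposite sense were met.

**Acid fragment (C3–C15)**

Step 1
Reactants: 1 meso-2,4-dimethylglutaric anhydride
Product: 2 (2R,4S)-5-methoxy-2,4-dimethyl-5-oxopentanoic acid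
Conditions: MeOH (10 equiv), (DHQD)2AQN (10 mol%), Et2O, −40 °C
Reagents that add atoms: methanol, CO
Why: Cinchona-alkaloid-catalysed enantiotopos-selective alcoholysis of a meso anhydride (general-base delivery of methanol to one of the two enantiotopic carbonyls) should fix both methyl-bearing centres C4 and C6 at once from the cis relationship already present in 1.

Step 2
Reactants: 2 (2R,4S)-5-methoxy-2,4-dimethyl-5-oxopentanoic acid
Product: 3 methyl (2S,4R)-5-hydroxy-2,4-dimethylpentanoate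
Conditions: BH3·SMe2, THF, 0 °C to rt; MeOH quench
Reagents that add atoms: none
Why: Chemoselective borane reduction of the free carboxylic acid (through its acyloxyborane) should leave the methyl ester and both stereocentres untouched.

Step 3
Reactants: 3 methyl (2S,4R)-5-hydroxy-2,4-dimethylpentanoate
Product: 4 methyl (2S,4R)-2,4-dimethyl-5-oxopentanoate
Conditions: Dess–Martin periodinane, NaHCO3, CH2Cl2, 0 °C; used at once
Reagents that add atoms: none
Why: Buffered Dess–Martin oxidation should give the α-branched aldehyde without epimerisation at C6.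

Step 4
Reactants: 4 methyl (2S,4R)-2,4-dimethyl-5-oxopentanoate; 5 (3-carboxypropyl)triphenylphosphonium bromide
Product: 7 (4Z,6R,8S)-9-methoxy-6,8-dimethyl-9-oxonon-4-enoic acid, via phosphorus ylide 6 (not isolated)
Conditions: 5, NaHMDS (2 equiv per 5), THF, 0 °C; then 4, −78 °C to rt; aq. HCl work-up
Reagents that add atoms: none
Why: Wittig olefination with the non-stabilised carboxylate ylide should add C8–C11 at low temperature without touching the ester or the α-centre; the Z alkene geometry is irrelevant because it is hydrogenated next.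

Step 5
Reactants: 7 (4Z,6R,8S)-9-methoxy-6,8-dimethyl-9-oxonon-4-enoic acid
Product: 8 (6S,8S)-9-methoxy-6,8-dimethyl-9-oxononanoic acid
Conditions: H2 (1 atm), Pd/C, EtOAc, rt
Reagents that add atoms: none
Why: Heterogeneous catalytic hydrogenation should saturate C7=C8 and nothing else.

Step 6
Reactants: 8 (6S,8S)-9-methoxy-6,8-dimethyl-9-oxononanoic acid
Product: 9 methyl (2S,4S)-9-chloro-2,4-dimethyl-9-oxononanoate
Conditions: (COCl)2, DMF (cat.), CH2Cl2, 0 °C to rt
Reagents that add atoms: oxalyl chloride, O=C(Cl)C(=O)Cl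
Why: Acid chloride formation through the Vilsmeier-type chloroiminium species occurs at the unbranched C11 carboxyl, so no stereocentre is at risk.

Step 7
Reactants: 10 but-3-en-1-ol
Product: 11 but-3-en-1-yl N,N-diisopropylcarbamate
Conditions: CbCl, Et3N, CH2Cl2, reflux
Reagents that add atoms: N,N-diisopropylcarbamoyl chloride, CC(C)N(C(C)C)C(=O)Cl
Why: O-Carbamoylation installs the directing and leaving group needed for α-lithiation.

Step 8
Reactants: 11 but-3-en-1-yl N,N-diisopropylcarbamate; 12 2-ethyl-4,4,5,5-tetramethyl-1,3,2-dioxaborolane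
Product: 15 2-[(3S)-hex-5-en-3-yl]-4,4,5,5-tetramethyl-1,3,2-dioxaborolane, via lithiated carbamate 13 (not isolated), via boronate complex 14 (not isolated)
Conditions: s-BuLi, (−)-sparteine, Et2O, −78 °C; then 12, −78 °C; then MgBr2·OEt2, reflux
Reagents that add atoms: none
Why: Sparteine-mediated lithiation–borylation should set the boron-bearing C15 centre as S, through removal of the pro-S hydrogen, borylation with retention and a Matteson-type 1,2-metallate shift of ethyl with inversion at carbon.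

Step 9
Reactants: 15 2-[(3S)-hex-5-en-3-yl]-4,4,5,5-tetramethyl-1,3,2-dioxaborolane; 9 methyl (2S,4S)-9-chloro-2,4-dimethyl-9-oxononanoate
Product: 17 methyl (2S,4S,13S)-2,4-dimethyl-9-oxo-13-(Bpin)pentadecanoate, via alkylzirconocene 16 (not isolated)
Conditions: Cp2Zr(H)Cl, THF, rt; then 9, CuBr·SMe2 (10 mol%), 0 °C to rt
Reagents that add atoms: none
Why: Hydrozirconation places zirconium on the terminal carbon C12, and copper-catalysed acylation of the alkylzirconocene by the acid chloride should form the C11 ketone while the methyl ester and the secondary C–B bond stay inert.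

Step 10
Reactants: 17 methyl (2S,4S,13S)-2,4-dimethyl-9-oxo-13-(Bpin)pentadecanoate
Product: 18 (2S,4S,13S)-2,4-dimethyl-9-oxo-13-(Bpin)pentadecanoic acid
Conditions: LiOH, THF/MeOH/H2O, 0 °C to rt; then aq. HCl to pH 3
Reagents that add atoms: lithium hydroxide, [Li+].[OH-]
Why: Mild saponification of the methyl ester should be faster than α-epimerisation at C4, and the pinacol boronate is recovered on acidification.

**Polyol–diene fragment (C16–C26)**

Step 11
Reactants: 19 (3S)-4-amino-3-hydroxybutanoic acid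
Product: 20 (3S)-4-[(tert-butoxycarbonyl)amino]-3-hydroxybutanoic acid
Conditions: Boc2O, NaOH, dioxane/H2O, 0 °C to rt; then aq. HCl to pH 3
Reagents that add atoms: di-tert-butyl dicarbonate, CC(C)(C)OC(=O)OC(=O)OC(C)(C)C
Why: N-Acylation of the amine protects N27, and the chiral-pool centre that becomes C25 is not touched.

Step 12
Reactants: 20 (3S)-4-[(tert-butoxycarbonyl)amino]-3-hydroxybutanoic acid
Product: 21 tert-butyl N-[(2S)-2,4-dihydroxybutyl]carbamate
Conditions: BH3·SMe2, THF, 0 °C to rt; MeOH quench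
Reagents that add atoms: none
Why: Chemoselective borane reduction of the carboxylic acid should give the primary alcohol (C23) without reducing the carbamate.

Step 13
Reactants: 22 acrolein
Product: 23 prop-2-ene-1,1-diyl dibenzoate
Conditions: benzoic anhydride, H2SO4 (cat.), CH2Cl2, 0 °C to rt
Reagents that add atoms: benzoic anhydride, O=C(OC(=O)c1ccccc1)c1ccccc1
Why: Acid-catalysed acylal formation turns the aldehyde into the allylic gem-dicarboxylate that serves as α-acyloxy-allyl donor.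

Step 14
Reactants: 21 tert-butyl N-[(2S)-2,4-dihydroxybutyl]carbamate; 23 prop-2-ene-1,1-diyl dibenzoate
Product: 25 (3R,4S,6S)-7-[(tert-butoxycarbonyl)amino]-4,6-dihydroxyhept-1-en-3-yl benzoate, via hydroxy aldehyde 24 (not isolated)
Conditions: [Ir(cod)Cl]2 (2.5 mol%), (R)-SEGPHOS (5 mol%), 4-cyano-3-nitrobenzoic acid (10 mol%), K3PO4 (1 equiv), THF, 90 °C
Reagents that add atoms: none
Why: Iridium-catalysed transfer-hydrogenative carbonyl (α-acyloxy)allylation dehydrogenates only the primary alcohol to aldehyde 24, which the (E)-σ-allyliridium species from 23 attacks through a closed chair transition state (C22/C23 anti) on the face set by the (R)-SEGPHOS catalyst (23S), overriding the resident C25 centre.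

Step 15
Reactants: 25 (3R,4S,6S)-7-[(tert-butoxycarbonyl)amino]-4,6-dihydroxyhept-1-en-3-yl benzoate
Product: 26 tert-butyl N-[(2S,4S,5R)-2,4,5-trihydroxyhept-6-en-1-yl]carbamate
Conditions: K2CO3 (cat.), MeOH, 0 °C to rt
Reagents that add atoms: none
Why: Base-catalysed transesterification removes the benzoate without affecting the carbamate or the stereocentres.

Step 16
Reactants: 26 tert-butyl N-[(2S,4S,5R)-2,4,5-trihydroxyhept-6-en-1-yl]carbamate
Product: 27 tert-butyl N-[(2S,4S,5R)-2,4,5-tris(TBS-oxy)hept-6-en-1-yl]carbamate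
Conditions: TBSOTf (3.3 equiv), 2,6-lutidine, CH2Cl2, −78 to 0 °C
Reagents that add atoms: tert-butyldimethylsilyl trifluoromethanesulfonate, CC(C)(C)[Si](C)(C)OS(=O)(=O)C(F)(F)F
Why: Silyl triflate silylation covers the hindered vicinal diol and the C25 hydroxyl at low temperature, where the Boc group is not yet cleaved.

Step 17
Reactants: 28 (E)-(2-bromovinyl)trimethylsilane; 29 methyl propiolate
Product: 30 methyl (4E)-5-(trimethylsilyl)pent-4-en-2-ynoate
Conditions: PdCl2(PPh3)2 (5 mol%), CuI (10 mol%), K2CO3, THF, 50 °C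
Reagents that add atoms: none
Why: Sonogashira coupling with an inorganic base (to avoid amine conjugate addition to the propiolate) should join C17 and C18 with retention of the E vinylsilane.

Step 18
Reactants: 30 methyl (4E)-5-(trimethylsilyl)pent-4-en-2-ynoate
Product: 31 methyl (2E,4E)-2-(tributylstannyl)-5-(trimethylsilyl)penta-2,4-dienoate
Conditions: Bu3SnH, Pd(PPh3)4 (2 mol%), THF, 0 °C
Reagents that add atoms: tributyltin hydride, CCCC[SnH](CCCC)CCCC
Why: Palladium-catalysed syn-hydrostannation of an ynoate places tin α to the ester and hydrogen on C18, which fixes the C18=C19 geometry with C17 cis to the ester carbon.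

Step 19
Reactants: 31 methyl (2E,4E)-2-(tributylstannyl)-5-(trimethylsilyl)penta-2,4-dienoate
Product: 32 methyl (2E,4E)-2-iodo-5-(trimethylsilyl)penta-2,4-dienoate
Conditions: I2, CH2Cl2, 0 °C
Reagents that add atoms: iodine, II
Why: Iododestannylation proceeds with retention at C19 and is much faster than attack on the vinylsilane.

Step 20
Reactants: 27 tert-butyl N-[(2S,4S,5R)-2,4,5-tris(TBS-oxy)hept-6-en-1-yl]carbamate; 32 methyl (2E,4E)-2-iodo-5-(trimethylsilyl)penta-2,4-dienoate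
Product: 34 methyl (2Z,5R,6S,8S)-9-[(tert-butoxycarbonyl)amino]-5,6,8-tris(TBS-oxy)-2-[(2E)-3-(trimethylsilyl)prop-2-en-1-ylidene]nonanoate, via alkylborane 33 (not isolated)
Conditions: 9-BBN dimer, THF, rt; then 32, PdCl2(dppf) (5 mol%), AsPh3, Cs2CO3, DMF/THF/H2O, rt
Reagents that add atoms: none
Why: Anti-Markovnikov hydroboration at C20 followed by B-alkyl Suzuki–Miyaura coupling with the α-iodo enoate should form C19–C20 with retention of the alkene geometry.

Step 21
Reactants: 34 methyl (2Z,5R,6S,8S)-9-[(tert-butoxycarbonyl)amino]-5,6,8-tris(TBS-oxy)-2-[(2E)-3-(trimethylsilyl)prop-2-en-1-ylidene]nonanoate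
Product: 35 tert-butyl N-[(2S,4S,5R,8Z,10E)-2,4,5-tris(TBS-oxy)-8-(hydroxymethyl)-11-(trimethylsilyl)undeca-8,10-dien-1-yl]carbamate
Conditions: DIBAL-H, CH2Cl2, −78 °C; Rochelle salt work-up
Reagents that add atoms: none
Why: 1,2-Reduction of the dienoate by DIBAL-H gives the C19 hydroxymethyl group, and the carbamate survives at −78 °C.

Step 22
Reactants: 35 tert-butyl N-[(2S,4S,5R,8Z,10E)-2,4,5-tris(TBS-oxy)-8-(hydroxymethyl)-11-(trimethylsilyl)undeca-8,10-dien-1-yl]carbamate
Product: 36 tert-butyl N-[(2S,4S,5R,8Z,10E)-2,4,5-tris(TBS-oxy)-8-(TBS-oxymethyl)-11-(trimethylsilyl)undeca-8,10-dien-1-yl]carbamate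
Conditions: TBSCl, imidazole, DMF, rt
Reagents that add atoms: tert-butyldimethylsilyl chloride, CC(C)(C)[Si](C)(C)Cl
Why: Standard silylation protects the primary allylic alcohol so that all four hydroxyls carry the same group for one final deprotection.

Step 23
Reactants: 36 tert-butyl N-[(2S,4S,5R,8Z,10E)-2,4,5-tris(TBS-oxy)-8-(TBS-oxymethyl)-11-(trimethylsilyl)undeca-8,10-dien-1-yl]carbamate
Product: 37 tert-butyl N-[(2S,4S,5R,8Z,10E)-2,4,5-tris(TBS-oxy)-8-(TBS-oxymethyl)-11-iodoundeca-8,10-dien-1-yl]carbamate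
Conditions: N-iodosuccinimide, 2,6-lutidine, (CF3)2CHOH, 0 °C
Reagents that add atoms: N-iodosuccinimide, O=C1CCC(=O)N1I
Why: Ipso-iododesilylation is steered to C16 by the β-silyl effect and should retain the E geometry in the ionising fluoroalcohol.

Step 24
Reactants: 37 tert-butyl N-[(2S,4S,5R,8Z,10E)-2,4,5-tris(TBS-oxy)-8-(TBS-oxymethyl)-11-iodoundeca-8,10-dien-1-yl]carbamate
Product: 39 (2S,4S,5R,8Z,10E)-2,4,5-tris(TBS-oxy)-8-(TBS-oxymethyl)-11-iodoundeca-8,10-dien-1-amine, via trimethylsilyl carbamate 38 (not isolated)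
Conditions: TMSOTf, 2,6-lutidine, CH2Cl2, 0 °C; then MeOH
Reagents that add atoms: none
Why: Silyl-triflate-mediated Boc cleavage (tert-butyl loss to the silyl carbamate, then methanolysis and decarboxylation) frees the amine under buffered conditions that spare the TBS ethers and the dienyl iodide.

**Assembly and ring closure**

Step 25
Reactants: 40 L-norvaline
Product: 41 (2S)-2-hydroxypentanoic acid
Conditions: NaNO2, 1 M H2SO4, 0 °C to rt
Reagents that add atoms: water, O
Why: Diazotisation of an α-amino acid gives the α-hydroxy acid with net retention (double inversion through the α-lactone), so the C1 centre comes from the chiral pool.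

Step 26
Reactants: 39 (2S,4S,5R,8Z,10E)-2,4,5-tris(TBS-oxy)-8-(TBS-oxymethyl)-11-iodoundeca-8,10-dien-1-amine; 41 (2S)-2-hydroxypentanoic acid
Product: 43 (2S)-2-hydroxy-N-[(2S,4S,5R,8Z,10E)-2,4,5-tris(TBS-oxy)-8-(TBS-oxymethyl)-11-iodoundeca-8,10-dien-1-yl]pentanamide, via benzotriazolyl ester 42 (not isolated)
Conditions: EDC·HCl, HOBt, i-Pr2NEt, CH2Cl2, 0 °C to rt
Reagents that add atoms: none
Why: Carbodiimide/HOBt amide coupling is selective for the amine over the free α-hydroxyl and does not racemise an α-hydroxy acid.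

Step 27
Reactants: 18 (2S,4S,13S)-2,4-dimethyl-9-oxo-13-(Bpin)pentadecanoic acid; 43 (2S)-2-hydroxy-N-[(2S,4S,5R,8Z,10E)-2,4,5-tris(TBS-oxy)-8-(TBS-oxymethyl)-11-iodoundeca-8,10-dien-1-yl]pentanamide
Product: 45 (2S)-1-oxo-1-{[(2S,4S,5R,8Z,10E)-2,4,5-tris(TBS-oxy)-8-(TBS-oxymethyl)-11-iodoundeca-8,10-dien-1-yl]amino}pentan-2-yl (2S,4S,13S)-2,4-dimethyl-9-oxo-13-(Bpin)pentadecanoate, via mixed anhydride 44 (not isolated)
Conditions: 2,4,6-trichlorobenzoyl chloride, Et3N, THF, rt; then 43, DMAP, toluene, rt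
Reagents that add atoms: none
Why: Yamaguchi esterification acylates the only free hydroxyl (O2) with retention at C1, and the short contact time with DMAP should limit epimerisation at C4.

Step 28
Reactants: 45 seco ester with C15–Bpin and C16–I
Product: 46 potassium trifluoroborate of 45 (C15–BF3K)
Conditions: aq. KHF2, MeOH, 0 °C to rt; pinacol removed by azeotrope
Reagents that add atoms: potassium hydrogen difluoride, [K+].[F-].F
Why: Fluoride exchange at boron gives the bench-stable trifluoroborate as a slow-release form of the secondary boronic acid, without touching the C15 configuration.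

Step 29
Reactants: 46 potassium trifluoroborate of 45 (C15–BF3K)
Product: 48 tetra-TBS macrocycle (target with TBS on O22 O23 O25 and on the C19 hydroxymethyl oxygen), via boronic acid 47 (not isolated)
Conditions: Pd(P(t-Bu)3)2 (15 mol%), K2CO3 (3 equiv), degassed toluene/H2O 2:1, 80 °C, syringe-pump addition of 46 to a final 2 mM
Reagents that add atoms: none
Why: Proposed new method: zerovalent palladium bearing P(t-Bu)3 adds oxidatively into the C16–I bond with retention of the 16E geometry, the trifluoroborate hydrolyses slowly to boronic acid 47, the unactivated secondary C15–B bond transmetalates to the hydroxo-palladium centre through an open backside (invertive SE2) transition state, and C(sp3)–C(sp2) reductive elimination forms C15–C16. The closest known reaction types are the stereoinvertive Suzuki–Miyaura coupling of enantioenriched unactivated secondary alkyltrifluoroborates with aryl chlorides under bulky trialkylphosphine–palladium catalysis and the B-alkyl Suzuki macrocyclisation of primary alkylboranes onto alkenyl iodides; the two have not been combined on a secondary boron centre and a dienyl iodide. The 28-membered ring is closed end to end, by reductive elimination from a 29-membered palladacycle in which the boron end and the iodide end of one chain have met. C15 is transferred, not created: the S C–B centre from step 8 is expected to invert to the R configuration of the target. The step needs reductive elimination to outrun β-hydride elimination and chain walking (bulky electron-rich P(t-Bu)3 and a conjugated dienyl partner), cyclisation to outrun oligomerisation (high dilution and slow release of 47), and retention of the 16E,18Z diene (both palladium steps at C16 are stereoretentive). The ester, ketone, amide and silyl ethers should be inert to aqueous K2CO3 in the biphasic medium.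

Step 30
Reactants: 48 tetra-TBS macrocycle
Product: 49 target macrocycle CNP0523849.1
Conditions: HF·pyridine, pyridine/THF, 0 °C to rt
Reagents that add atoms: none
Why: Buffered fluoride desilylation removes all four TBS ethers under mildly acidic conditions that avoid acyl migration or lactone opening by the freed hydroxyls.

**Compound list**

1 | meso-2,4-dimethylglutaric anhydride [(3R,5S)-3,5-dimethyloxane-2,6-dione] | O=C1[C@@H](C)C[C@@H](C)C(=O)O1 | starting material
2 | (2R,4S)-5-methoxy-2,4-dimethyl-5-oxopentanoic acid | COC(=O)[C@@H](C)C[C@@H](C)C(=O)O | intermediate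
3 | methyl (2S,4R)-5-hydroxy-2,4-dimethylpentanoate | COC(=O)[C@@H](C)C[C@@H](C)CO | intermediate
4 | methyl (2S,4R)-2,4-dimethyl-5-oxopentanoate | COC(=O)[C@@H](C)C[C@@H](C)C=O | intermediate
5 | (3-carboxypropyl)triphenylphosphonium bromide | OC(=O)CCC[P+](c1ccccc1)(c1ccccc1)c1ccccc1.[Br-] | starting material
6 | sodium 4-(triphenylphosphoranylidene)butanoate (ylide) | [Na+].[O-]C(=O)CCC=P(c1ccccc1)(c1ccccc1)c1ccccc1 | intermediate
7 | (4Z,6R,8S)-9-methoxy-6,8-dimethyl-9-oxonon-4-enoic acid | COC(=O)[C@@H](C)C[C@@H](C)/C=C\CCC(=O)O | intermediate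
8 | (6S,8S)-9-methoxy-6,8-dimethyl-9-oxononanoic acid | COC(=O)[C@@H](C)C[C@@H](C)CCCCC(=O)O | intermediate
9 | methyl (2S,4S)-9-chloro-2,4-dimethyl-9-oxononanoate | COC(=O)[C@@H](C)C[C@@H](C)CCCCC(=O)Cl | intermediate
10 | but-3-en-1-ol | C=CCCO | starting material
11 | but-3-en-1-yl N,N-diisopropylcarbamate | C=CCCOC(=O)N(C(C)C)C(C)C | intermediate
12 | 2-ethyl-4,4,5,5-tetramethyl-1,3,2-dioxaborolane | CCB1OC(C)(C)C(C)(C)O1 | starting material
13 | (S)-1-lithiobut-3-en-1-yl N,N-diisopropylcarbamate (sparteine complex) | C=CC[C@H]([Li])OC(=O)N(C(C)C)C(C)C | intermediate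
14 | lithium (S)-[1-(carbamoyloxy)but-3-en-1-yl](ethyl)pinacolatoborate | [Li+].C=CC[C@@H](OC(=O)N(C(C)C)C(C)C)[B-]1(CC)OC(C)(C)C(C)(C)O1 | intermediate
15 | 2-[(3S)-hex-5-en-3-yl]-4,4,5,5-tetramethyl-1,3,2-dioxaborolane | C=CC[C@H](CC)B1OC(C)(C)C(C)(C)O1 | intermediate
16 | chlorobis(cyclopentadienyl)[(4S)-4-(Bpin)hexyl]zirconium | Cl[Zr](C1C=CC=C1)(C1C=CC=C1)CCC[C@H](CC)B1OC(C)(C)C(C)(C)O1 | intermediate
17 | methyl (2S,4S,13S)-2,4-dimethyl-9-oxo-13-(Bpin)pentadecanoate | COC(=O)[C@@H](C)C[C@@H](C)CCCCC(=O)CCC[C@H](CC)B1OC(C)(C)C(C)(C)O1 | intermediate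
18 | (2S,4S,13S)-2,4-dimethyl-9-oxo-13-(Bpin)pentadecanoic acid | OC(=O)[C@@H](C)C[C@@H](C)CCCCC(=O)CCC[C@H](CC)B1OC(C)(C)C(C)(C)O1 | intermediate
19 | (3S)-4-amino-3-hydroxybutanoic acid ((S)-GABOB) | OC(=O)C[C@H](O)CN | starting material
20 | (3S)-4-[(tert-butoxycarbonyl)amino]-3-hydroxybutanoic acid | OC(=O)C[C@H](O)CNC(=O)OC(C)(C)C | intermediate
21 | tert-butyl N-[(2S)-2,4-dihydroxybutyl]carbamate | OCC[C@H](O)CNC(=O)OC(C)(C)C | intermediate
22 | acrolein | C=CC=O | starting material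
23 | prop-2-ene-1,1-diyl dibenzoate | C=CC(OC(=O)c1ccccc1)OC(=O)c1ccccc1 | intermediate
24 | tert-butyl N-[(2S)-2-hydroxy-4-oxobutyl]carbamate | O=CC[C@H](O)CNC(=O)OC(C)(C)C | intermediate
25 | (3R,4S,6S)-7-[(tert-butoxycarbonyl)amino]-4,6-dihydroxyhept-1-en-3-yl benzoate | C=C[C@@H](OC(=O)c1ccccc1)[C@@H](O)C[C@H](O)CNC(=O)OC(C)(C)C | intermediate
26 | tert-butyl N-[(2S,4S,5R)-2,4,5-trihydroxyhept-6-en-1-yl]carbamate | C=C[C@@H](O)[C@@H](O)C[C@H](O)CNC(=O)OC(C)(C)C | intermediate
27 | tert-butyl N-[(2S,4S,5R)-2,4,5-tris(TBS-oxy)hept-6-en-1-yl]carbamate | C=C[C@@H](O[Si](C)(C)C(C)(C)C)[C@@H](O[Si](C)(C)C(C)(C)C)C[C@H](O[Si](C)(C)C(C)(C)C)CNC(=O)OC(C)(C)C | intermediate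
28 | (E)-(2-bromovinyl)trimethylsilane | C[Si](C)(C)/C=C/Br | starting material
29 | methyl propiolate | C#CC(=O)OC | starting material
30 | methyl (4E)-5-(trimethylsilyl)pent-4-en-2-ynoate | C[Si](C)(C)/C=C/C#CC(=O)OC | intermediate
31 | methyl (2E,4E)-2-(tributylstannyl)-5-(trimethylsilyl)penta-2,4-dienoate | C[Si](C)(C)/C=C/C=C(\C(=O)OC)[Sn](CCCC)(CCCC)CCCC | intermediate
32 | methyl (2E,4E)-2-iodo-5-(trimethylsilyl)penta-2,4-dienoate | C[Si](C)(C)/C=C/C=C(\C(=O)OC)I | intermediate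
33 | B-alkyl-9-BBN adduct of 27 (boron on C20) | C1CC2CCCC(C1)B2CC[C@@H](O[Si](C)(C)C(C)(C)C)[C@@H](O[Si](C)(C)C(C)(C)C)C[C@H](O[Si](C)(C)C(C)(C)C)CNC(=O)OC(C)(C)C | intermediate
34 | methyl (2Z,5R,6S,8S)-9-[(tert-butoxycarbonyl)amino]-5,6,8-tris(TBS-oxy)-2-[(2E)-3-(trimethylsilyl)prop-2-en-1-ylidene]nonanoate | C[Si](C)(C)/C=C/C=C(\C(=O)OC)CC[C@@H](O[Si](C)(C)C(C)(C)C)[C@@H](O[Si](C)(C)C(C)(C)C)C[C@H](O[Si](C)(C)C(C)(C)C)CNC(=O)OC(C)(C)C | intermediate
35 | tert-butyl N-[(2S,4S,5R,8Z,10E)-2,4,5-tris(TBS-oxy)-8-(hydroxymethyl)-11-(trimethylsilyl)undeca-8,10-dien-1-yl]carbamate | C[Si](C)(C)/C=C/C=C(\CO)CC[C@@H](O[Si](C)(C)C(C)(C)C)[C@@H](O[Si](C)(C)C(C)(C)C)C[C@H](O[Si](C)(C)C(C)(C)C)CNC(=O)OC(C)(C)C | intermediate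
36 | tert-butyl N-[(2S,4S,5R,8Z,10E)-2,4,5-tris(TBS-oxy)-8-(TBS-oxymethyl)-11-(trimethylsilyl)undeca-8,10-dien-1-yl]carbamate | C[Si](C)(C)/C=C/C=C(\CO[Si](C)(C)C(C)(C)C)CC[C@@H](O[Si](C)(C)C(C)(C)C)[C@@H](O[Si](C)(C)C(C)(C)C)C[C@H](O[Si](C)(C)C(C)(C)C)CNC(=O)OC(C)(C)C | intermediate
37 | tert-butyl N-[(2S,4S,5R,8Z,10E)-2,4,5-tris(TBS-oxy)-8-(TBS-oxymethyl)-11-iodoundeca-8,10-dien-1-yl]carbamate | I/C=C/C=C(\CO[Si](C)(C)C(C)(C)C)CC[C@@H](O[Si](C)(C)C(C)(C)C)[C@@H](O[Si](C)(C)C(C)(C)C)C[C@H](O[Si](C)(C)C(C)(C)C)CNC(=O)OC(C)(C)C | intermediate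
38 | trimethylsilyl N-[(2S,4S,5R,8Z,10E)-2,4,5-tris(TBS-oxy)-8-(TBS-oxymethyl)-11-iodoundeca-8,10-dien-1-yl]carbamate | I/C=C/C=C(\CO[Si](C)(C)C(C)(C)C)CC[C@@H](O[Si](C)(C)C(C)(C)C)[C@@H](O[Si](C)(C)C(C)(C)C)C[C@H](O[Si](C)(C)C(C)(C)C)CNC(=O)O[Si](C)(C)C | intermediate
39 | (2S,4S,5R,8Z,10E)-2,4,5-tris(TBS-oxy)-8-(TBS-oxymethyl)-11-iodoundeca-8,10-dien-1-amine | I/C=C/C=C(\CO[Si](C)(C)C(C)(C)C)CC[C@@H](O[Si](C)(C)C(C)(C)C)[C@@H](O[Si](C)(C)C(C)(C)C)C[C@H](O[Si](C)(C)C(C)(C)C)CN | intermediate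
40 | L-norvaline | CCC[C@H](N)C(=O)O | starting material
41 | (2S)-2-hydroxypentanoic acid | CCC[C@H](O)C(=O)O | intermediate
42 | 1H-benzotriazol-1-yl (2S)-2-hydroxypentanoate | CCC[C@H](O)C(=O)On1nnc2ccccc12 | intermediate
43 | (2S)-2-hydroxy-N-[(2S,4S,5R,8Z,10E)-2,4,5-tris(TBS-oxy)-8-(TBS-oxymethyl)-11-iodoundeca-8,10-dien-1-yl]pentanamide | I/C=C/C=C(\CO[Si](C)(C)C(C)(C)C)CC[C@@H](O[Si](C)(C)C(C)(C)C)[C@@H](O[Si](C)(C)C(C)(C)C)C[C@H](O[Si](C)(C)C(C)(C)C)CNC(=O)[C@@H](O)CCC | intermediate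
44 | mixed anhydride of 18 with 2,4,6-trichlorobenzoic acid | O=C(OC(=O)[C@@H](C)C[C@@H](C)CCCCC(=O)CCC[C@H](CC)B1OC(C)(C)C(C)(C)O1)c1c(Cl)cc(Cl)cc1Cl | intermediate
45 | seco ester: (2S)-1-oxo-1-{[(2S,4S,5R,8Z,10E)-2,4,5-tris(TBS-oxy)-8-(TBS-oxymethyl)-11-iodoundeca-8,10-dien-1-yl]amino}pentan-2-yl (2S,4S,13S)-2,4-dimethyl-9-oxo-13-(Bpin)pentadecanoate | I/C=C/C=C(\CO[Si](C)(C)C(C)(C)C)CC[C@@H](O[Si](C)(C)C(C)(C)C)[C@@H](O[Si](C)(C)C(C)(C)C)C[C@H](O[Si](C)(C)C(C)(C)C)CNC(=O)[C@H](CCC)OC(=O)[C@@H](C)C[C@@H](C)CCCCC(=O)CCC[C@H](CC)B1OC(C)(C)C(C)(C)O1 | intermediate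
46 | potassium trifluoroborate of 45 (C15–BF3K, S at C15) | I/C=C/C=C(\CO[Si](C)(C)C(C)(C)C)CC[C@@H](O[Si](C)(C)C(C)(C)C)[C@@H](O[Si](C)(C)C(C)(C)C)C[C@H](O[Si](C)(C)C(C)(C)C)CNC(=O)[C@H](CCC)OC(=O)[C@@H](C)C[C@@H](C)CCCCC(=O)CCC[C@H](CC)[B-](F)(F)F.[K+] | intermediate
47 | boronic acid of 45 (C15–B(OH)2) | I/C=C/C=C(\CO[Si](C)(C)C(C)(C)C)CC[C@@H](O[Si](C)(C)C(C)(C)C)[C@@H](O[Si](C)(C)C(C)(C)C)C[C@H](O[Si](C)(C)C(C)(C)C)CNC(=O)[C@H](CCC)OC(=O)[C@@H](C)C[C@@H](C)CCCCC(=O)CCC[C@H](CC)B(O)O | intermediate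
48 | tetra-TBS macrocycle (28-membered ring; TBS on O22, O23, O25 and on the C19 hydroxymethyl oxygen; C15 R) | CCC[C@@H]1OC(=O)[C@@H](C)C[C@@H](C)CCCCC(=O)CCC[C@@H](CC)/C=C/C=C(\CO[Si](C)(C)C(C)(C)C)CC[C@@H](O[Si](C)(C)C(C)(C)C)[C@@H](O[Si](C)(C)C(C)(C)C)C[C@H](O[Si](C)(C)C(C)(C)C)CNC1=O | intermediate
49 | target CNP0523849.1 (28-membered macrolactone-lactam) | CCC[C@@H]1OC(=O)[C@@H](C)C[C@@H](C)CCCCC(=O)CCC[C@@H](CC)/C=C/C=C(\CO)CC[C@@H](O)[C@@H](O)C[C@H](O)CNC1=O | target

**Step count and risks**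

Total step count: 30. Longest linear sequence: 15 steps (steps 11, 12, 14, 15, 16, 20, 21, 22, 23, 24, 26, 27, 28, 29, 30; from 19 to 49).

Steps most likely to fail:

1. Step 29 (proposed new method). Transmetalation of the hindered secondary C–B bond may be slow inside the large ring, so that proto-deiodination, oligomerisation, β-hydride elimination with chain walking, or incomplete stereochemical fidelity (mixed retention and inversion) compete. The fallback uses known chemistry: it makes C15–C16 by an intermolecular Zweifel olefination and closes the ring at the lactone. It sets out from carbamate 11 and dienyl iodide 37 and comes back at 48. Lithiation–borylation of 11 as in step 8, with (+)-sparteine in place of (−)-sparteine, should give the enantiomeric boronic ester 2-[(3R)-hex-5-en-3-yl]-4,4,5,5-tetramethyl-1,3,2-dioxaborolane F1. Iodide 37 is N-deprotonated and lithiated by iodine–lithium exchange (t-BuLi, −78 °C) and added to F1. The resulting boronate complex is taken through the syn-elimination form of the Zweifel olefination (PhSeCl, then m-CPBA), which proceeds with retention at C15 and at the alkene and should give the N-Boc tetraene F2. Hydrozirconation of the terminal alkene of F2 and copper-catalysed acylation with acid chloride 9 (as in step 9) should give the methyl keto ester F3. Boc cleavage (TMSOTf, 2,6-lutidine) gives the amine F4, coupling with acid 41 (EDC, HOBt) gives the hydroxy amide F5, and saponification (LiOH) gives the seco hydroxy acid F6. Yamaguchi macrolactonisation of F6 at high dilution closes the O2–C3 bond and gives 48.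

2. Step 14. The aldehyde face may be poorly controlled against the resident C25 centre, the secondary alcohol may be dehydrogenated competitively, or the benzoate may migrate, giving isomer mixtures. The fallback sets out from diol 21 and comes back at triol 26. Selective oxidation of the primary alcohol (TEMPO, PhI(OAc)2) gives aldehyde 24 as an isolated compound. Reagent-controlled allylboration with the tartrate allylboronate diisopropyl (4S,5S)-2-[(2E)-3-[(cyclohexyloxy)dimethylsilyl]prop-2-en-1-yl]-1,3,2-dioxaborolane-4,5-dicarboxylate F7 passes through a chair transition state and should give the anti-β-hydroxy allylsilane tert-butyl N-[(2S,4S,5R)-5-[(cyclohexyloxy)dimethylsilyl]-2,4-dihydroxyhept-6-en-1-yl]carbamate F8. Fleming–Tamao oxidation (H2O2, KF, KHCO3) converts C–Si into C–OH with retention and gives 26.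

3. Step 9. Zirconium-to-copper transmetalation of the alkyl group may be incomplete, and residual Zr–H may reduce the acid chloride. The fallback sets out from boronic ester 15 and acid 8 and comes back at ketone 17. Anti-Markovnikov hydroiodination of 15 (9-BBN; then I2, NaOMe) should give the iodide 2-[(3S)-6-iodohexan-3-yl]-4,4,5,5-tetramethyl-1,3,2-dioxaborolane F9, and zinc insertion (Zn, LiCl, THF) gives the zinc reagent [(4S)-4-(Bpin)hexyl]zinc iodide F10. Acid 8 is converted (EtSH, EDC, DMAP) into the thioester methyl (2S,4S)-9-(ethylsulfanyl)-2,4-dimethyl-9-oxononanoate F11. Fukuyama coupling of F10 with F11 (PdCl2(PPh3)2, toluene/THF, rt) gives 17.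

Further compounds

F1 | step 29 | 2-[(3R)-hex-5-en-3-yl]-4,4,5,5-tetramethyl-1,3,2-dioxaborolane | C=CC[C@@H](CC)B1OC(C)(C)C(C)(C)O1
F2 | step 29 | tert-butyl N-[(2S,4S,5R,8Z,10E,12R)-2,4,5-tris(TBS-oxy)-8-(TBS-oxymethyl)-12-ethylpentadeca-8,10,14-trien-1-yl]carbamate | C=CC[C@@H](CC)/C=C/C=C(\CO[Si](C)(C)C(C)(C)C)CC[C@@H](O[Si](C)(C)C(C)(C)C)[C@@H](O[Si](C)(C)C(C)(C)C)C[C@H](O[Si](C)(C)C(C)(C)C)CNC(=O)OC(C)(C)C
F3 | step 29 | methyl (2S,4S,13R,14E,16Z,20R,21S,23S)-24-[(tert-butoxycarbonyl)amino]-20,21,23-tris(TBS-oxy)-17-(TBS-oxymethyl)-13-ethyl-2,4-dimethyl-9-oxotetracosa-14,16-dienoate | COC(=O)[C@@H](C)C[C@@H](C)CCCCC(=O)CCC[C@@H](CC)/C=C/C=C(\CO[Si](C)(C)C(C)(C)C)CC[C@@H](O[Si](C)(C)C(C)(C)C)[C@@H](O[Si](C)(C)C(C)(C)C)C[C@H](O[Si](C)(C)C(C)(C)C)CNC(=O)OC(C)(C)C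
F4 | step 29 | methyl (2S,4S,13R,14E,16Z,20R,21S,23S)-24-amino-20,21,23-tris(TBS-oxy)-17-(TBS-oxymethyl)-13-ethyl-2,4-dimethyl-9-oxotetracosa-14,16-dienoate | COC(=O)[C@@H](C)C[C@@H](C)CCCCC(=O)CCC[C@@H](CC)/C=C/C=C(\CO[Si](C)(C)C(C)(C)C)CC[C@@H](O[Si](C)(C)C(C)(C)C)[C@@H](O[Si](C)(C)C(C)(C)C)C[C@H](O[Si](C)(C)C(C)(C)C)CN
F5 | step 29 | methyl (2S,4S,13R,14E,16Z,20R,21S,23S)-24-{[(2S)-2-hydroxypentanoyl]amino}-20,21,23-tris(TBS-oxy)-17-(TBS-oxymethyl)-13-ethyl-2,4-dimethyl-9-oxotetracosa-14,16-dienoate | COC(=O)[C@@H](C)C[C@@H](C)CCCCC(=O)CCC[C@@H](CC)/C=C/C=C(\CO[Si](C)(C)C(C)(C)C)CC[C@@H](O[Si](C)(C)C(C)(C)C)[C@@H](O[Si](C)(C)C(C)(C)C)C[C@H](O[Si](C)(C)C(C)(C)C)CNC(=O)[C@@H](O)CCC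
F6 | step 29 | (2S,4S,13R,14E,16Z,20R,21S,23S)-24-{[(2S)-2-hydroxypentanoyl]amino}-20,21,23-tris(TBS-oxy)-17-(TBS-oxymethyl)-13-ethyl-2,4-dimethyl-9-oxotetracosa-14,16-dienoic acid | OC(=O)[C@@H](C)C[C@@H](C)CCCCC(=O)CCC[C@@H](CC)/C=C/C=C(\CO[Si](C)(C)C(C)(C)C)CC[C@@H](O[Si](C)(C)C(C)(C)C)[C@@H](O[Si](C)(C)C(C)(C)C)C[C@H](O[Si](C)(C)C(C)(C)C)CNC(=O)[C@@H](O)CCC
F7 | step 14 | diisopropyl (4S,5S)-2-[(2E)-3-[(cyclohexyloxy)dimethylsilyl]prop-2-en-1-yl]-1,3,2-dioxaborolane-4,5-dicarboxylate | CC(C)OC(=O)[C@H]1OB(C/C=C/[Si](C)(C)OC2CCCCC2)O[C@@H]1C(=O)OC(C)C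
F8 | step 14 | tert-butyl N-[(2S,4S,5R)-5-[(cyclohexyloxy)dimethylsilyl]-2,4-dihydroxyhept-6-en-1-yl]carbamate | C=C[C@@H]([Si](C)(C)OC1CCCCC1)[C@@H](O)C[C@H](O)CNC(=O)OC(C)(C)C
F9 | step 9 | 2-[(3S)-6-iodohexan-3-yl]-4,4,5,5-tetramethyl-1,3,2-dioxaborolane | ICCC[C@H](CC)B1OC(C)(C)C(C)(C)O1
F10 | step 9 | [(4S)-4-(Bpin)hexyl]zinc iodide | I[Zn]CCC[C@H](CC)B1OC(C)(C)C(C)(C)O1
F11 | step 9 | methyl (2S,4S)-9-(ethylsulfanyl)-2,4-dimethyl-9-oxononanoate | COC(=O)[C@@H](C)C[C@@H](C)CCCCC(=O)SCC
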